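Reading the equivalents as a yield is the pitfall here. The bench rule says that a bis adduct takes two partners, so its share of the substrate charged reaches E over two, with E the equivalents of partner to substrate. In the noon run E is 1.00, so the rule promises 50.0%, yet the reading at 120 s is 25.9%, about half of that. The rule gives a ceiling, not a forecast.

| flask | substrate | partner | temperature | remark | time |
|---|---|---|---|---|---|
| autumn | 0.61 mM | 1 mM | −42 °C | run made earlier |  |
| noon | 1 mM | 1 mM | −26 °C | run made earlier |  |
| Monday's | 0.50 mM | 1.00 mM |  | at −20 °C until 40 s, from then on at −50 °C | 2.0 min |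
| Thursday's | 2.0 mM | 1.00 mM |  | at −20 °C throughout | 2.0 min |

autumn run (percent of the substrate charged)

| time / min | bis adduct / % | substrate / % |
|---|---|---|
| 1.33 | 58.0 | 8.7 |
| 3.00 | 60.8 | 7.5 |
| 4.00 | 62.5 | 6.2 |
| 6.00 | 63.5 | 8.2 |

noon run (percent of the substrate charged)

| time / s | bis adduct / % | substrate / % |
|---|---|---|
| 15.0 | 24.5 | 29.7 |
| 40.0 | 25.9 | 27.7 |
| 80.0 | 27.4 | 28.2 |
| 120 | 25.9 | 26.5 |

(scatter of a reading: 1 percentage point)

- which one finishes higher in amount of bis adduct, in percent of the substrate charged ("neither" within 2 percentage points) (Monday's / Thursday's / neither)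
- amount of bis adduct at the end, in percent of the substrate charged, Monday's
- amount of bis adduct at the end, in percent of the substrate charged, Thursday's



A ledger counts the partner. Let s and b be the substrate and bis adduct as fractions of the substrate charged, and take mono adduct as the rest. Partner found in adducts per substrate charged is then u, which is one minus s plus b. The share of the charged partner so found, f = u/E, is 99.4% at noon. In the autumn run at 6.00 min, with E at 1.64, it reads 94.7%.

As an assumption for flasks where substrate remains, take b as roughly c times the square of the converted fraction x. The noon reading at 120 s gives c as 0.479. Taking f as one, x plus b equals E, so this rule puts x at one at E of 1.48, and that is its border.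

Thursday's, at E of 0.500, lies below it, with partner as the limiting reagent, and the rule gives b near 8.33%. Monday's, at E of 2.00, lies above it. Setting s at zero there and borrowing the autumn f, the ledger gives 89.5%.

The forecast also picks Monday's, with 78% (69% to 86%) for Monday's and 7% (5% to 9.5%) for Thursday's, on the ground that “partner is exactly stoichiometric, so the end is kinetically limited”, and its Monday's figure stands lower than the ledger's.

Monday's ends at 86.5% and Thursday's at 7.05%, so Monday's finishes higher.

    substrate + partner → mono adduct (k = 1200 M⁻¹ s⁻¹, Ea = 36.0 kJ mol⁻¹)
    partner + mono adduct → bis adduct (k = 720 M⁻¹ s⁻¹, Ea = 35.0 kJ mol⁻¹)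
    partner + bis adduct ⇌ triple product (K = 650 M⁻¹, k = 110 M⁻¹ s⁻¹, Ea = 41.0 kJ mol⁻¹, ΔH = −16.0 kJ mol⁻¹)
    partner ⇌ dormant form (K = 0.610, k = 0.0820 s⁻¹, Ea = 63.0 kJ mol⁻¹, ΔH = −38.0 kJ mol⁻¹)
    (constants at −20 °C)

At 2.00 min Monday's still holds 10.4% mono adduct, with 1.8% of its partner free. Counted from s and b as before, f in Monday's comes to 92.9%, beside the autumn 94.7%. A flask like Monday's but with 0.40 mM of partner ends with 37.6% substrate. That substrate and the autumn f, with E at 0.800, give b as 13.4%, and that flask held 17.4%.

Readings and results stem from a simulated flask on assumed constants; scatter was added.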